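(Readings and results stem from a simulated flask with made-up constants, and the scatter is random.)

In a one-step world with a fixed chance of uptake per second, ln c(free monomer) falls along a straight line, and the grey run of this flask does not.

- grey: free monomer 20 mM; initiator 1 mol%; the very flask that is asked about, followed so far
- flask: free monomer 20 mM; initiator 1 mol%; time 2.5 min

grey run (percent of the free monomer charged)

| time / s | monomer in chains / % | free monomer / % |
|---|---|---|
| 10.0 | 10.4 | 89.7 |
| 20.0 | 32.9 | 67.2 |
| 30.0 | 54.7 | 45.8 |
| 40.0 | 70.9 | 29.3 |
| 50.0 | 82.5 | 18.0 |
| 60.0 | 89.2 | 10.5 |
| 80.0 | 95.8 | 4.2 |

(scatter of a reading: 0.3 percentage points)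

- average number of monomer units in a chain (chains begun, living or dead) at 2.5 min
- part of the free monomer that has reacted at 2.5 min

- the average divides the monomer in chains by the number of chains begun, living and dead together
- the analysis behind the earlier runs scatters by 0.3 percentage points, standard deviation
- steps that have been proposed: free monomer + initiator -> living end + monomer in chains; free monomer + living end -> monomer in chains + living end; 2 initiator -> spent initiator
- the earlier runs do not show the number of chains; that part of a forecast is a guess

Over the first 10.0 s the slope was 0.0109 /s. Between 50.0 s and 80.0 s it stood at 0.0485 /s, steeper. I called this the end slope λ: a pseudo-first-order constant, the chance per second that a free monomer unit is taken up, which counts the living ends. Drawn back from the last reading, the line gave a lag of 14.7 s. Carried forward to 2.5 min, it left 0.141% free monomer, so I reckoned c at 99.9%.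

For the chains I compared two rates. Taking the slope to grow steadily from zero over the first reading, I found that at this early pace it reaches λ in 22.3 s. The free monomer readings, summed over time as a fraction of charge, give 32.9 s. This sum is longer than that time; I read the gap as fading initiator, which on this reckoning held on average 67.9% of its charge. I assumed a steady fall, which puts the loss at 64.2% of its charge. If all of that began chains, dp is 156; if the side step took half, dp is 312. That split was my weak link, and I committed to the geometric mean, 220.

The forecast, saying “Chain count is the weak part”, gave 270 (160 to 600), above mine, and 99.8% (99.3% to >99.9%).

The flask gave dp 227 and c 99.9%.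

    free monomer + initiator → living end + monomer in chains (k = 1.06 /M/s)
    free monomer + living end → monomer in chains + living end, rate k2*[living end]*[free monomer] (k = 596 /M/s)
    2 initiator → spent initiator (k = 23.9 /M/s)

With k2 in hand, the weak link could be reforged: the reading λ/k2 is 0.0814 mM of living ends, and it puts dp at 246. At 2.50 min the neighbour flask with 0.6 mol% of initiator held 0.0653 mM of living ends, and this flask held 0.0878 mM. Scaling λ by that ratio gives 0.0361 /s, and with the lag kept, 0.756% free monomer is left. That neighbour gave dp 304 and kept 0.72% of its free monomer.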